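**Strategy.** Ring C is cut at C2–C3. C2 is an aldehyde-level carbon held between O1 and the electron-rich ring B, so an O1=C2 oxocarbenium ion is easily reached. C3 carries oxygen and lies α to the C4 ketone, so it can act as an ene-diol carbon nucleophile. The 3-oxygen is therefore used as tether and leaving group: the ring B aldehyde is tied to O1 and O3 as a seven-membered cyclic acetal, the ketone is enolised, and a chiral acid ionises C2–O3. C3 then recaptures C2, contracting the dioxepine to the chromanone, releasing 3-OH and setting C2 and C3 (trans) in one operation.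

Key step: step 14

Remark: the lavandulyl stereocentre keeps one spatial arrangement throughout; its descriptor is (S) in 5–7 (C=O or CH2O outranks isopropenyl) and (R) once its CH2 is bonded to ring A.
Remark: the sense of induction of the chiral acid in step 14 cannot be predicted with confidence; the first run is to establish which catalyst enantiomer delivers the (2R,3R) series.
Remark: 19 and 20 are carried as mixtures of epimers at the acetal carbon, which is destroyed in step 14.

Step 1
Reactants: 1 (S)-4-benzyl-1,3-oxazolidin-2-one; 2 3-methylbut-2-enoyl chloride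
Product: 3 (S)-4-benzyl-3-(3-methylbut-2-enoyl)-1,3-oxazolidin-2-one
Conditions: n-BuLi, THF, −78 °C; then 2, −78 → 0 °C
Reagents that add atoms: none
Why: N-acylation of the lithiated oxazolidinone by the acid chloride is the standard entry to Evans imides and creates no stereocentre.

Step 2
Reactants: 3 (S)-4-benzyl-3-(3-methylbut-2-enoyl)-1,3-oxazolidin-2-one; 4 1-bromo-3-methylbut-2-ene (prenyl bromide)
Product: 5 (S)-4-benzyl-3-[(2S)-5-methyl-2-(prop-1-en-2-yl)hex-4-enoyl]-1,3-oxazolidin-2-one
Conditions: NaN(SiMe3)2, THF, −78 °C; then 4, −78 → −40 °C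
Reagents that add atoms: none
Why: Evans asymmetric alkylation in its deconjugative form, in which γ-deprotonation of the s-cis enoyl imide gives the chelated (Z)-dienolate that is alkylated at the α-carbon on the face opposite the C4 benzyl group, setting the (S) centre that bears the isopropenyl group.

Step 3
Reactants: 5 (S)-4-benzyl-3-[(2S)-5-methyl-2-(prop-1-en-2-yl)hex-4-enoyl]-1,3-oxazolidin-2-one
Product: 6 (S)-lavandulol [(2S)-5-methyl-2-(prop-1-en-2-yl)hex-4-en-1-ol]
Conditions: LiBH4, H2O (1 equiv), Et2O, 0 °C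
Reagents that add atoms: none
Why: Reductive cleavage of the imide by borohydride releases the primary alcohol and the auxiliary without touching the α-stereocentre or the two alkenes.

Step 4
Reactants: 6 (S)-lavandulol
Product: 7 (S)-lavandulyl tosylate [(2S)-5-methyl-2-(prop-1-en-2-yl)hex-4-en-1-yl 4-methylbenzenesulfonate]
Conditions: TsCl, Et3N, DMAP (cat.), CH2Cl2, 0 °C
Reagents that add atoms: p-toluenesulfonyl chloride, Cc1ccc(cc1)S(=O)(=O)Cl
Why: O-sulfonylation of a primary alcohol gives a leaving group suited to SN2 coupling and does not involve the stereocentre.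

Step 5
Reactants: 8 2,4-dihydroxybenzaldehyde
Product: 9 2,4-bis(methoxymethoxy)benzaldehyde
Conditions: MOMCl, NaH, DMF, 0 °C → rt
Reagents that add atoms: chloromethyl methyl ether, COCCl
Why: Williamson-type O-alkylation of both phenoxides (the chelated 2-OH needs the strong base) installs acetal protecting groups that survive base, fluoride and weak acid.

Step 6
Reactants: 10 phloroglucinol
Product: 11 5-(triisopropylsilyloxy)benzene-1,3-diol
Conditions: TIPSCl (1.0 equiv), imidazole, DMF, 0 °C
Reagents that add atoms: chlorotriisopropylsilane, CC(C)[Si](Cl)(C(C)C)C(C)C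
Why: Statistical mono-silylation of the symmetric triol (bis-silyl ether and triol are separable and recyclable) marks the oxygen that becomes O5 with a bulky, non-directing group.

Step 7
Reactants: 11 5-(triisopropylsilyloxy)benzene-1,3-diol
Product: 12 [3,5-bis(methoxymethoxy)phenoxy]triisopropylsilane
Conditions: MOMCl, iPr2NEt, CH2Cl2, 0 °C → rt
Reagents that add atoms: chloromethyl methyl ether, COCCl
Why: MOM protection of the two remaining phenols provides the ortho-directing groups for the three metalations and the final protecting groups of O1 and O7.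

Step 8
Reactants: 12 [3,5-bis(methoxymethoxy)phenoxy]triisopropylsilane; 7 (S)-lavandulyl tosylate
Product: 13 {3,5-bis(methoxymethoxy)-4-[(2R)-5-methyl-2-(prop-1-en-2-yl)hex-4-en-1-yl]phenoxy}triisopropylsilane
Conditions: n-BuLi, THF, 0 °C; MgBr2·OEt2; then 7, Li2CuCl4 (5 mol %), THF/NMP, 0 °C → rt
Reagents that add atoms: none
Why: Directed ortho-metalation occurs at the only position flanked by two MOM ethers (the silyl ether shields its own ortho positions), and the derived aryl Grignard couples with the primary tosylate in a copper-catalysed Kochi-type sp2–sp3 coupling by SN2 at CH2, which cannot disturb the β-stereocentre.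

Step 9
Reactants: 13 {3,5-bis(methoxymethoxy)-4-[(2R)-lavandulyl]phenoxy}triisopropylsilane; 14 2,2-dimethyloxetane
Product: 15 4-{2,4-bis(methoxymethoxy)-3-[(2R)-5-methyl-2-(prop-1-en-2-yl)hex-4-en-1-yl]-6-(triisopropylsilyloxy)phenyl}-2-methylbutan-2-ol
Conditions: s-BuLi, TMEDA, THF, −78 → −40 °C; then BF3·OEt2, 14, −78 °C
Reagents that add atoms: none
Why: The two remaining ring positions are equivalent, so MOM-directed ortho-lithiation is regiochemically unambiguous, and the BF3-activated oxetane is opened by the aryllithium at its unsubstituted CH2 to give the tertiary alcohol directly.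

Step 10
Reactants: 15 4-{2,4-bis(methoxymethoxy)-3-[(2R)-lavandulyl]-6-(triisopropylsilyloxy)phenyl}-2-methylbutan-2-ol; 16 2-(tert-butyldimethylsilyloxy)-N-methoxy-N-methylacetamide
Product: 17 2-(tert-butyldimethylsilyloxy)-1-{3-(3-hydroxy-3-methylbutyl)-4,6-bis(methoxymethoxy)-5-[(2R)-5-methyl-2-(prop-1-en-2-yl)hex-4-en-1-yl]-2-(triisopropylsilyloxy)phenyl}ethan-1-one
Conditions: s-BuLi (2.1 equiv), TMEDA, THF, −78 → −40 °C; then 16, −78 → 0 °C
Reagents that add atoms: none
Why: Deprotonation of the alcohol and of the last ring C–H gives a dianion whose aryllithium adds once to the amide (Weinreb ketone synthesis), the chelated tetrahedral adduct preventing over-addition.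

Step 11
Reactants: 17 the silyloxy ketone
Product: 18 2-hydroxy-1-{2-hydroxy-5-(3-hydroxy-3-methylbutyl)-4-(methoxymethoxy)-3-[(2R)-5-methyl-2-(prop-1-en-2-yl)hex-4-en-1-yl]-6-(triisopropylsilyloxy)phenyl}ethan-1-one
Conditions: HCl (0.5 M), MeOH, 0 °C → rt
Reagents that add atoms: none
Why: Mild acid methanolysis cleaves the primary silyl ether and, selectively, the MOM ether ortho to the ketone (the emerging phenol is hydrogen-bonded to C=O), while the para MOM ether between two alkyl groups and the aryl silyl ether should persist, so that O1 alone is unmasked.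

Step 12
Reactants: 18 the phenol–ketol; 9 2,4-bis(methoxymethoxy)benzaldehyde
Product: 19 2-[2,4-bis(methoxymethoxy)phenyl]-7-(3-hydroxy-3-methylbutyl)-8-(methoxymethoxy)-9-[(2R)-5-methyl-2-(prop-1-en-2-yl)hex-4-en-1-yl]-6-(triisopropylsilyloxy)-2H-1,3-benzodioxepin-5(4H)-one
Conditions: HC(OMe)3, PPTS (cat.), benzene, 4 Å MS, 50 °C
Reagents that add atoms: none
Why: Acid-catalysed transacetalisation of the dimethyl acetal of 9 formed in situ with the phenol O1–H and the primary alcohol O3–H closes the seven-membered cyclic acetal, the sieves removing methanol, and the configuration of the acetal carbon is of no consequence.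

Step 13
Reactants: 19 the benzodioxepinone
Product: 20 the 5-(trimethylsilyloxy)-2H-1,3-benzodioxepine (C3=C4 enol silane of 19 with the tertiary alcohol as its trimethylsilyl ether)
Conditions: LiN(SiMe3)2, TMSCl, Et3N, THF, −78 °C
Reagents that add atoms: chlorotrimethylsilane, C[Si](C)(C)Cl
Why: The ketone has a single enolisable position (C3), so amide-base enolisation with in situ O-silylation (silyl enol ether formation) gives the ring-constrained cis enol silane and also caps the tertiary alcohol, which would otherwise quench the cation of step 14.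

Step 14
Reactants: 20 the enol silane
Product: 22 (2R,3R)-2-[2,4-bis(methoxymethoxy)phenyl]-3,5-dihydroxy-6-(3-hydroxy-3-methylbutyl)-7-(methoxymethoxy)-8-[(2R)-5-methyl-2-(prop-1-en-2-yl)hex-4-en-1-yl]chroman-4-one, via tris-silylated chromanone 21 (not isolated)
Conditions: confined N-triflyl imidodiphosphorimidate (IDPi) Brønsted acid with 3,3′-diaryl-BINOL backbones (5 mol %; the antipode that gives (2R,3R)-21), toluene, −60 °C; then Bu4NF, AcOH, THF, 0 °C
Reagents that add atoms: none
Why: Proposed new method: the acid, or its silylated form generated from the enol silane, ionises the C2–O3 bond to a contact ion pair of the O1=C2 oxocarbenium ion (stabilised by the 2,4-dioxygenated ring B) and the chiral anion, in which the tethered 1,2-bis(silyloxy)alkene attacks C2 through C3 (Mukaiyama aldol-type) and silyl transfer from the C4 oxocarbenium ion to the anion closes the cycle. The closest known reaction types are the Petasis–Ferrier rearrangement of cyclic enol acetals and chiral-anion-controlled additions of enol silanes to oxocarbenium ions. Ring C is closed in a 6-(enolendo)-endo-trig mode, equivalent to a disrotatory closure of the C3=C4–C4a=C8a–O1=C2 array. C2 and C3 arise together: the ring-imposed enol geometry (O3 cis to C4a) and the E-oxocarbenium ion (ring B anti to ring A) place ring B and the 3-oxygen trans, which is also the diequatorial, thermodynamically preferred arrangement, while the absolute (2R,3R) sense has to come from the confined chiral anion. The step needs C- over O-attack of the enol and C2–O3 over C2–O1 ionisation; O-attack gives a 1,3-benzodioxin that re-ionises and drains to the ketone, and C2–O1 ionisation is reversible and cannot close a ring. Buffered fluoride then removes the three silyl groups.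

Step 15
Reactants: 22 the tris-MOM flavanonol
Product: 24 (2R,3R)-2-(2,4-dihydroxyphenyl)-3,5,7-trihydroxy-6-(3-hydroxy-3-methylbutyl)-8-[(2R)-5-methyl-2-(prop-1-en-2-yl)hex-4-en-1-yl]chroman-4-one (CNP0183552.3), via hexakis-O-trimethylsilyl ether 23 (not isolated)
Conditions: TMSOTf, 2,2′-bipyridyl, MeCN, 0 °C → rt; then H2O, rt
Reagents that add atoms: none
Why: Silyl triflate with 2,2′-bipyridyl converts aryl MOM ethers into aryl silyl ethers under non-protic conditions (MOM ether cleavage) and water then hydrolyses all O–Si bonds, so that protic acid, which would cyclise the free phenols onto the tertiary alcohol or the lavandulyl alkenes, is avoided and no stereocentre is touched.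

**Compound list**

1 | (S)-4-benzyl-1,3-oxazolidin-2-one | O=C1N[C@@H](Cc2ccccc2)CO1 | starting material
2 | 3-methylbut-2-enoyl chloride | CC(C)=CC(Cl)=O | starting material
3 | (S)-4-benzyl-3-(3-methylbut-2-enoyl)-1,3-oxazolidin-2-one | CC(C)=CC(=O)N1[C@@H](Cc2ccccc2)COC1=O | intermediate
4 | 1-bromo-3-methylbut-2-ene | CC(C)=CCBr | starting material
5 | (S)-4-benzyl-3-[(2S)-5-methyl-2-(prop-1-en-2-yl)hex-4-enoyl]-1,3-oxazolidin-2-one | C=C(C)[C@H](CC=C(C)C)C(=O)N1[C@@H](Cc2ccccc2)COC1=O | intermediate
6 | (S)-lavandulol | C=C(C)[C@H](CC=C(C)C)CO | intermediate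
7 | (S)-lavandulyl tosylate | C=C(C)[C@H](CC=C(C)C)COS(=O)(=O)c1ccc(C)cc1 | intermediate
8 | 2,4-dihydroxybenzaldehyde | O=Cc1ccc(O)cc1O | starting material
9 | 2,4-bis(methoxymethoxy)benzaldehyde | COCOc1ccc(C=O)c(OCOC)c1 | intermediate
10 | phloroglucinol | Oc1cc(O)cc(O)c1 | starting material
11 | 5-(triisopropylsilyloxy)benzene-1,3-diol | CC(C)[Si](Oc1cc(O)cc(O)c1)(C(C)C)C(C)C | intermediate
12 | [3,5-bis(methoxymethoxy)phenoxy]triisopropylsilane | COCOc1cc(OCOC)cc(O[Si](C(C)C)(C(C)C)C(C)C)c1 | intermediate
13 | {3,5-bis(methoxymethoxy)-4-[(2R)-lavandulyl]phenoxy}triisopropylsilane | C=C(C)[C@H](CC=C(C)C)Cc1c(OCOC)cc(O[Si](C(C)C)(C(C)C)C(C)C)cc1OCOC | intermediate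
14 | 2,2-dimethyloxetane | CC1(C)CCO1 | starting material
15 | 4-{2,4-bis(methoxymethoxy)-3-[(2R)-lavandulyl]-6-(triisopropylsilyloxy)phenyl}-2-methylbutan-2-ol | C=C(C)[C@H](CC=C(C)C)Cc1c(OCOC)c(CCC(C)(C)O)c(O[Si](C(C)C)(C(C)C)C(C)C)cc1OCOC | intermediate
16 | 2-(tert-butyldimethylsilyloxy)-N-methoxy-N-methylacetamide | CON(C)C(=O)CO[Si](C)(C)C(C)(C)C | starting material
17 | aryl silyloxymethyl ketone (O1 and O7 as MOM ethers, O5 as TIPS ether) | C=C(C)[C@H](CC=C(C)C)Cc1c(OCOC)c(CCC(C)(C)O)c(O[Si](C(C)C)(C(C)C)C(C)C)c(C(=O)CO[Si](C)(C)C(C)(C)C)c1OCOC | intermediate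
18 | aryl hydroxymethyl ketone with free O1–H | C=C(C)[C@H](CC=C(C)C)Cc1c(OCOC)c(CCC(C)(C)O)c(O[Si](C(C)C)(C(C)C)C(C)C)c(C(=O)CO)c1O | intermediate
19 | 2-aryl-2H-1,3-benzodioxepin-5(4H)-one (both epimers at the acetal carbon) | C=C(C)[C@H](CC=C(C)C)Cc1c(OCOC)c(CCC(C)(C)O)c(O[Si](C(C)C)(C(C)C)C(C)C)c2c1OC(c1ccc(OCOC)cc1OCOC)OCC2=O | intermediate
20 | 5-(trimethylsilyloxy)-2H-1,3-benzodioxepine, side-chain alcohol as TMS ether (both epimers at the acetal carbon) | C=C(C)[C@H](CC=C(C)C)Cc1c(OCOC)c(CCC(C)(C)O[Si](C)(C)C)c(O[Si](C(C)C)(C(C)C)C(C)C)c2c1OC(c1ccc(OCOC)cc1OCOC)OC=C2O[Si](C)(C)C | intermediate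
21 | (2R,3R)-3-O-TMS, 5-O-TIPS, side-chain O-TMS chromanone (not isolated) | C=C(C)[C@H](CC=C(C)C)Cc1c(OCOC)c(CCC(C)(C)O[Si](C)(C)C)c(O[Si](C(C)C)(C(C)C)C(C)C)c2c1O[C@H](c1ccc(OCOC)cc1OCOC)[C@@H](O[Si](C)(C)C)C2=O | intermediate
22 | (2R,3R)-7,2′,4′-tris-O-MOM flavanonol with free 3-OH, 5-OH and tertiary OH | C=C(C)[C@H](CC=C(C)C)Cc1c(OCOC)c(CCC(C)(C)O)c(O)c2c1O[C@H](c1ccc(OCOC)cc1OCOC)[C@@H](O)C2=O | intermediate
23 | hexakis-O-trimethylsilyl ether of the target (not isolated) | C=C(C)[C@H](CC=C(C)C)Cc1c(O[Si](C)(C)C)c(CCC(C)(C)O[Si](C)(C)C)c(O[Si](C)(C)C)c2c1O[C@H](c1ccc(O[Si](C)(C)C)cc1O[Si](C)(C)C)[C@@H](O[Si](C)(C)C)C2=O | intermediate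
24 | CNP0183552.3 | C=C(C)[C@H](CC=C(C)C)Cc1c(O)c(CCC(C)(C)O)c(O)c2c1O[C@H](c1ccc(O)cc1O)[C@@H](O)C2=O | target

**Step count.** 15 steps in total; the longest linear sequence is 12 steps (1 → 3 → 5 → 6 → 7 → 13 → 15 → 17 → 18 → 19 → 20 → 22 → 24).

**Steps most likely to fail**

Step 14 (proposed new method). The highly stabilised, loosely paired cation may be discriminated poorly by the chiral anion, giving low facial selectivity. The cation may also be captured intermolecularly by an electron-rich arene, or the O-alkylated isomer may fail to drain to the ketone. The fallback uses the established chalcone-epoxide route and sets out from 15. Lithiation as in step 10 and acylation with N-methoxy-N-methylacetamide should give the aryl methyl ketone F1. Directed aldol addition to 9 (LiN(SiMe3)2, THF, −78 °C) followed by mesylation–elimination of the secondary benzylic alcohol (MsCl, Et3N, then DBU) should give the (E)-chalcone F2. Juliá–Colonna epoxidation (poly-L-leucine, urea–H2O2, DBU, THF) is expected to give the (αR,βS)-epoxy ketone F3. Dilute HCl in MeOH at 0 °C should remove the ketone-flanked O1 MOM ether, and the freed phenol opens the epoxide at the benzylic carbon to the trans 5-O-silyl flavanonol F4, with C3 retained from Cα. Bu4NF/AcOH then returns the route to 22.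

Step 8. SN2 at the β-branched tosylate may be slow, so that elimination to the diene or protonation and homocoupling of the aryl metal take over. The fallback is a B-alkyl Suzuki–Miyaura coupling and sets out from 12 and 6. Lithiation of 12 as in step 8 and quenching with BrCCl2CCl2Br should give the aryl bromide F5. Alcohol 6 is converted into (S)-lavandulyl iodide F6 (I2, PPh3, imidazole). Iodine–lithium exchange (t-BuLi, Et2O, −78 °C) and trapping with B-methoxy-9-BBN should give the lithium alkyl(methoxy)borate F7, which is not isolated. Coupling of F7 with F5 (Pd(OAc)2, SPhos, K3PO4, THF/H2O, 60 °C) comes back to 13.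

Step 12. The equilibrium for a seven-membered aryl alkyl acetal may be unfavourable, or the electron-rich acetal may be lost again to acid during formation and isolation. The fallback replaces equilibrium acetalisation by kinetic oxidative closure and sets out from 18 and 9. Reduction of 9 (NaBH4, MeOH) gives [2,4-bis(methoxymethoxy)phenyl]methanol F8, which is converted into the benzylic chloride F9 (MsCl, Et3N, LiCl, THF, 0 °C; used crude). Selective O-alkylation of the phenol of 18 with F9 (K2CO3, DMF) should give the aryl benzyl ether F10. DDQ with 4 Å MS in CH2Cl2 at 0 °C then abstracts the benzylic hydride, and the primary alcohol O3–H captures the cation, coming back to 19.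

**Further compounds**

F1 | step 14 | 1-{3-(3-hydroxy-3-methylbutyl)-4,6-bis(methoxymethoxy)-5-[(2R)-lavandulyl]-2-(triisopropylsilyloxy)phenyl}ethan-1-one | C=C(C)[C@H](CC=C(C)C)Cc1c(OCOC)c(CCC(C)(C)O)c(O[Si](C(C)C)(C(C)C)C(C)C)c(C(C)=O)c1OCOC
F2 | step 14 | (E)-chalcone from F1 and 9 | C=C(C)[C@H](CC=C(C)C)Cc1c(OCOC)c(CCC(C)(C)O)c(O[Si](C(C)C)(C(C)C)C(C)C)c(C(=O)/C=C/c2ccc(OCOC)cc2OCOC)c1OCOC
F3 | step 14 | (αR,βS)-epoxy ketone of F2 | C=C(C)[C@H](CC=C(C)C)Cc1c(OCOC)c(CCC(C)(C)O)c(O[Si](C(C)C)(C(C)C)C(C)C)c(C(=O)[C@@H]2O[C@H]2c3ccc(OCOC)cc3OCOC)c1OCOC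
F4 | step 14 | (2R,3R)-5-O-triisopropylsilyl ether of 22 | C=C(C)[C@H](CC=C(C)C)Cc1c(OCOC)c(CCC(C)(C)O)c(O[Si](C(C)C)(C(C)C)C(C)C)c2c1O[C@H](c1ccc(OCOC)cc1OCOC)[C@@H](O)C2=O
F5 | step 8 | [4-bromo-3,5-bis(methoxymethoxy)phenoxy]triisopropylsilane | COCOc1cc(O[Si](C(C)C)(C(C)C)C(C)C)cc(OCOC)c1Br
F6 | step 8 | (S)-lavandulyl iodide | C=C(C)[C@H](CC=C(C)C)CI
F7 | step 8 | lithium B-methoxy-B-[(S)-lavandulyl]-9-borabicyclo[3.3.1]nonanate (not isolated) | [Li+].C=C(C)[C@H](CC=C(C)C)C[B-]1(OC)C2CCCC1CCC2
F8 | step 12 | [2,4-bis(methoxymethoxy)phenyl]methanol | COCOc1ccc(CO)c(OCOC)c1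
F9 | step 12 | 1-(chloromethyl)-2,4-bis(methoxymethoxy)benzene | COCOc1ccc(CCl)c(OCOC)c1
F10 | step 12 | O1-[2,4-bis(methoxymethoxy)benzyl] ether of 18 | C=C(C)[C@H](CC=C(C)C)Cc1c(OCOC)c(CCC(C)(C)O)c(O[Si](C(C)C)(C(C)C)C(C)C)c(C(=O)CO)c1OCc1ccc(OCOC)cc1OCOC
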